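**Retrosynthetic overview**
1. Ester C–O bond: target 9 ⇒ junenol 6 + O-acetyl-p-coumaric acid 7.
2. Exocyclic C=CH2 ⇒ ketone of trans-fused ketol 5 (methylenation).
3. Ring B (bond between the ketone α-carbon and the CHO carbon) ⇒ intramolecular aldol of keto-aldehyde 4; thermodynamic control sets three stereocentres from the quaternary one.
4. CHO ⇒ hydroformylation of the prenyl-type alkene of 3.
5. Quaternary stereocentre (first, and the only one set by a catalyst) ⇒ enantioselective amine/photocatalytic decarboxylative radical conjugate addition of 2 to 1. Ring A is bought; ring B is closed by the aldol.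

Assumptions: 5-methylhex-4-enoic acid 2 is taken as a catalogue compound; the enantiomer of amine A that gives (R)-3 is used, its sense of induction to be confirmed on the first run (both enantiomers of A are equally accessible).

Step 1
Reactants: 1 3-methylcyclohex-2-en-1-one; 2 5-methylhex-4-enoic acid
Product: 3 (3R)-3-methyl-3-(4-methylpent-3-en-1-yl)cyclohexan-1-one
Conditions: 2 (1.5 equiv), amine A [trans-2-(3,6-di-tert-butyl-9H-carbazol-9-yl)cyclohexan-1-amine, single enantiomer, 20 mol %], 4CzIPN (2 mol %), Cs2CO3 (10 mol %), degassed MeCN/H2O 20:1, blue LEDs (450 nm), 25 °C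
Reagents that add atoms: none
Why: Proposed new method: excited 4CzIPN oxidises the carboxylate of 2, loss of CO2 gives the nucleophilic primary 4-methylpent-3-enyl radical, this adds to the β-carbon of the chiral iminium ion of 1 and A on the face left open by the carbazole, and the α-iminyl radical cation is reduced at once by intramolecular electron transfer from the carbazole (turned over by reduced 4CzIPN) to an enamine that hydrolyses to 3, so the quaternary centre is set by the amine in a redox-neutral, metal-free cycle; the closest known reaction types are the primary-amine-catalysed enantioselective iminium-ion trapping of photogenerated heteroatom-stabilised radicals by β-substituted cyclic enones and the photoredox decarboxylative Giese addition, and the new element is an unstabilised primary alkyl radical made by decarboxylation in that manifold.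

Step 2
Reactants: 3 (3R)-3-methyl-3-(4-methylpent-3-en-1-yl)cyclohexan-1-one
Product: 4 2-isopropyl-4-[(1R)-1-methyl-3-oxocyclohexyl]butanal (about 1:1 epimers at C-2)
Conditions: Rh(acac)(CO)2 (1 mol %), P(O-2,4-tBu2C6H3)3 (10 mol %), CO/H2 1:1 (60 bar), toluene, 80 °C
Reagents that add atoms: carbon monoxide, [C-]#[O+]
Why: Rh-catalysed hydroformylation with a bulky phosphite accepts the trisubstituted alkene and puts the formyl group on the less substituted carbon (Keulemans' rule) while the ketone is inert; the new α-CHO centre forms unselectively and is corrected in step 3.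

Step 3
Reactants: 4 2-isopropyl-4-[(1R)-1-methyl-3-oxocyclohexyl]butanal
Product: 5 (4aR,7S,8S,8aS)-8-hydroxy-4a-methyl-7-(propan-2-yl)octahydronaphthalen-1(2H)-one
Conditions: K2CO3 (0.3 equiv), MeOH, 0 → 23 °C, 16 h
Reagents that add atoms: none
Why: Intramolecular aldol addition (6-enolexo) under reversible base catalysis: the aldehyde α-centre epimerises through its enolate, and ring closure, retro-aldol and enolisation at the ring-fusion carbon funnel both epimers of 4 to the most stable ketol (trans-fused, OH equatorial and hydrogen-bonded to C=O with no 1,3-diaxial contact to the angular methyl, isopropyl equatorial), so the three new stereocentres are set by thermodynamic control from the quaternary carbon; the other enolates can only give strained bridged adducts that revert, and the equatorial OH lies in the enolate plane, which slows E1cB dehydration.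

Step 4
Reactants: 5 (4aR,7S,8S,8aS)-8-hydroxy-4a-methyl-7-(propan-2-yl)octahydronaphthalen-1(2H)-one
Product: 6 junenol [(1S,2S,4aR,8aS)-4a-methyl-8-methylidene-2-(propan-2-yl)decahydronaphthalen-1-ol]
Conditions: Zn, CH2Br2, TiCl4 (pre-aged Lombardo reagent, 3 equiv), THF/CH2Cl2, 0 → 23 °C; aq. NaHCO3
Reagents that add atoms: dibromomethane, BrCBr
Why: Takai–Lombardo methylenation uses a non-basic gem-dimetallic CH2 reagent, so the enolisable β-hydroxy ketone is converted to the exocyclic alkene without retro-aldol, ring-fusion epimerisation or alkene migration (the free OH is carried as its titanium alkoxide); no stereocentre is touched.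

Step 5
Reactants: 6 junenol; 7 (2E)-3-[4-(acetyloxy)phenyl]prop-2-enoic acid
Product: 9 (1S,2S,4aR,8aS)-4a-methyl-8-methylidene-2-(propan-2-yl)decahydronaphthalen-1-yl (2E)-3-(4-hydroxyphenyl)prop-2-enoate, via junenyl 4-acetoxycinnamate 8 (not isolated)
Conditions: 7 (1.5 equiv), DCC (1.6 equiv), DMAP (0.2 equiv), CH2Cl2, 0 → 23 °C; then pyrrolidine (4 equiv), 0 → 23 °C, 30 min
Reagents that add atoms: none
Why: Steglich esterification of the menthol-like equatorial alcohol proceeds with retention at the carbinol carbon, and the aryl acetate is then cleaved in the same flask by chemoselective aminolysis because it is far more electrophilic than the hindered alkyl cinnamate; the (E)-alkene comes in with 7.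

**Compound list**
1 | 3-methylcyclohex-2-en-1-one | CC1=CC(=O)CCC1 | starting material
2 | 5-methylhex-4-enoic acid | CC(C)=CCCC(=O)O | starting material
3 | (3R)-3-methyl-3-(4-methylpent-3-en-1-yl)cyclohexan-1-one | O=C1CCC[C@](C)(CCC=C(C)C)C1 | intermediate
4 | 2-isopropyl-4-[(1R)-1-methyl-3-oxocyclohexyl]butanal (C-2 epimers, centre left undefined) | O=CC(C(C)C)CC[C@@]1(C)CCCC(=O)C1 | intermediate
5 | (4aR,7S,8S,8aS)-8-hydroxy-4a-methyl-7-(propan-2-yl)octahydronaphthalen-1(2H)-one | O=C1CCC[C@]2(C)CC[C@@H](C(C)C)[C@H](O)[C@@H]12 | intermediate
6 | junenol, (1S,2S,4aR,8aS)-4a-methyl-8-methylidene-2-(propan-2-yl)decahydronaphthalen-1-ol | C=C1CCC[C@]2(C)CC[C@@H](C(C)C)[C@H](O)[C@@H]12 | intermediate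
7 | (2E)-3-[4-(acetyloxy)phenyl]prop-2-enoic acid | CC(=O)Oc1ccc(/C=C/C(=O)O)cc1 | starting material
8 | (1S,2S,4aR,8aS)-4a-methyl-8-methylidene-2-(propan-2-yl)decahydronaphthalen-1-yl (2E)-3-[4-(acetyloxy)phenyl]prop-2-enoate | C=C1CCC[C@]2(C)CC[C@@H](C(C)C)[C@H](OC(=O)/C=C/c3ccc(OC(C)=O)cc3)[C@@H]12 | intermediate
9 | (1S,2S,4aR,8aS)-4a-methyl-8-methylidene-2-(propan-2-yl)decahydronaphthalen-1-yl (2E)-3-(4-hydroxyphenyl)prop-2-enoate | C=C1CCC[C@]2(C)CC[C@@H](C(C)C)[C@H](OC(=O)/C=C/c3ccc(O)cc3)[C@@H]12 | target

**Step count and risks**
Total steps: 5. Longest linear sequence: 5 (from 1).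

Most likely to fail:

Step 1 (the proposed new step). The risks are slow decarboxylation of a primary acid, low turnover of the amine and insufficient ee at the quaternary centre. The fallback sets out from 1 and uses known chemistry: 5-bromo-2-methylpent-2-ene and magnesium give (4-methylpent-3-en-1-yl)magnesium bromide F1, which is added to 1 under copper catalysis with a chiral N-heterocyclic carbene or phosphoramidite ligand (Cu(OTf)2 3 mol %, ligand 4 mol %, Et2O, −30 °C). This is the established asymmetric conjugate addition of primary alkyl Grignard reagents to 1, and it comes back to the route at 3.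

Step 2. The risk is alkene isomerisation before CO insertion, which would give the linear aldehyde, or no reaction at the trisubstituted alkene. The fallback sets out from 3: a Me2AlCl-promoted ene reaction with paraformaldehyde (CH2Cl2, −78 → 0 °C) places CH2OH on the less substituted alkene carbon and gives (3R)-3-[3-(hydroxymethyl)-4-methylpent-4-en-1-yl]-3-methylcyclohexan-1-one F2. Hydrogenation of the isopropenyl group (H2, Pd/C, EtOAc) gives (3R)-3-[3-(hydroxymethyl)-4-methylpentyl]-3-methylcyclohexan-1-one F3, and Dess–Martin oxidation of the primary alcohol returns to the route at 4.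

Step 3. The risks are dehydration and an unfavourable mixture; the trans/cis ring-fusion preference is estimated at roughly 1 kcal/mol, so some cis-fused ketol may accompany 5 and would have to be separated and re-equilibrated. The fallback sets out from 4 and installs the hydroxyl by a different bond-forming event. Compound 4 is driven on purpose to the condensation product (KOH, MeOH, 60 °C), (4aR,7S)-4a-methyl-7-(propan-2-yl)-3,4,4a,5,6,7-hexahydronaphthalen-1(2H)-one F4, whose C-7 equilibrates through the dienolate. Copper-catalysed conjugate borylation (CuCl, Xantphos, NaOtBu, B2pin2, MeOH, THF) from the face opposite the angular methyl and the isopropyl group gives (4aR,7R,8S,8aR)-4a-methyl-7-(propan-2-yl)-8-(4,4,5,5-tetramethyl-1,3,2-dioxaborolan-2-yl)octahydronaphthalen-1(2H)-one F5. Oxidation with NaBO3 (THF/H2O) proceeds with retention and comes back to the route at 5.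

**Further compounds**
F1 | step 1 | (4-methylpent-3-en-1-yl)magnesium bromide | CC(C)=CCC[Mg]Br
F2 | step 2 | (3R)-3-[3-(hydroxymethyl)-4-methylpent-4-en-1-yl]-3-methylcyclohexan-1-one (side-chain centre undefined) | C=C(C)C(CO)CC[C@@]1(C)CCCC(=O)C1
F3 | step 2 | (3R)-3-[3-(hydroxymethyl)-4-methylpentyl]-3-methylcyclohexan-1-one (side-chain centre undefined) | CC(C)C(CO)CC[C@@]1(C)CCCC(=O)C1
F4 | step 3 | (4aR,7S)-4a-methyl-7-(propan-2-yl)-3,4,4a,5,6,7-hexahydronaphthalen-1(2H)-one | O=C1CCC[C@]2(C)CC[C@@H](C(C)C)C=C12
F5 | step 3 | (4aR,7R,8S,8aR)-4a-methyl-7-(propan-2-yl)-8-(4,4,5,5-tetramethyl-1,3,2-dioxaborolan-2-yl)octahydronaphthalen-1(2H)-one | O=C1CCC[C@]2(C)CC[C@@H](C(C)C)[C@H](B3OC(C)(C)C(C)(C)O3)[C@@H]12
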